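**Retrosynthetic overview** (lactone C=O = C1; C2(Me), C3(=O), C4(OH)(CH2OH), C5, C6(OMe)=C7, C8(Me), C9, C10(=CH2), C11=C12(Me), C13(Et)–O)
- Last: desilylation, preceded by closure of the only ring of the target (the 14-membered lactone) at C10–C11 by Ni-catalysed electroreductive coupling of a (Z)-alkenyl iodide with a 2-chloroalkene, which also creates the diene.
- C2–C3: crossed Claisen condensation of the propionate of (S,Z)-1-iodo-2-methylpent-1-en-3-ol (from (S)-pent-1-yn-3-ol by anti-carbomagnesiation/iodination) onto a Seebach dioxolanone, which opens that temporary ring and frees the C4 hydroxyl.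
- C6=C7 (E)-enol ether: syn-hydroboration of an internal alkyne, then Cu-mediated methoxylation with retention.
- C5–C6: photochemical Cu-catalysed decarboxylative alkynylation of the malic-acid-derived dioxolanone acid (C4 set by enolate alkylation anti to tert-butyl) with an alkyne built from methyl (R)-3-bromo-2-methylpropanoate (C8) and 1,1-dichloroethene (C10).
- Ring order: dioxolanone first (temporary, from (S)-malic acid), macrolactone last; C2 settles thermodynamically.

Assumption: the freely epimerisable C2 (between the two carbonyls) is taken to prefer the (2R) configuration in the macrocycle, as in related 3-keto-14-membered macrolides, and (S)-pent-1-yn-3-ol and methyl (R)-3-bromo-2-methylpropanoate (the bromide of the Roche ester) are bought as single enantiomers.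

Step 1
Reactants: 1 (S)-malic acid
Product: 2 [(2S,4S)-2-tert-butyl-5-oxo-1,3-dioxolan-4-yl]acetic acid (cis-dioxolanone)
Conditions: t-BuCHO, p-TsOH (cat.), H2SO4 (cat.), pentane, reflux (Dean–Stark); recrystallisation
Reagents that add atoms: pivalaldehyde CC(C)(C)C=O
Why: Acid-catalysed acetalisation of the α-hydroxy acid unit (Seebach dioxolanone formation) gives the thermodynamic, crystalline cis acetal, so the new acetal centre is controlled by the malic acid stereocentre.

Step 2
Reactants: 2 [(2S,4S)-2-tert-butyl-5-oxo-1,3-dioxolan-4-yl]acetic acid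
Product: 4 [(2S,4R)-2-tert-butyl-5-oxo-4-{[(triisopropylsilyl)oxy]methyl}-1,3-dioxolan-4-yl]acetic acid, via dilithium enolate-carboxylate 3 (not isolated)
Conditions: LiN(SiMe3)2 (2.2 equiv), THF, −78 °C; then TOMCl (1.1 equiv), −78 → −30 °C; aq. citric acid
Reagents that add atoms: lithium bis(trimethylsilyl)amide [Li+].C[Si](C)(C)[N-][Si](C)(C)C; (triisopropylsiloxy)methyl chloride (TOMCl) ClCO[Si](C(C)C)(C(C)C)C(C)C
Why: Seebach self-regeneration of stereocentres: the enolate is alkylated by the α-chloro ether on the face anti to tert-butyl, so the CH2O arm takes the place of the former hydrogen and fixes the C4 quaternary centre (dr expected >95:5).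

Step 3
Reactants: 5 methyl (R)-3-bromo-2-methylpropanoate
Product: 7 methyl (S)-4-chloro-2-methylpent-4-enoate, via alkylzinc bromide 6 (not isolated)
Conditions: Zn dust, LiCl, THF, 50 °C; then CH2=CCl2 (5 equiv), PdCl2(DPEphos) (3 mol%), THF, 40 °C
Reagents that add atoms: zinc [Zn]; 1,1-dichloroethene C=C(Cl)Cl
Why: Zinc insertion gives a zinc homoenolate whose stereocentre is not the metalated carbon, and Negishi coupling with excess 1,1-dichloroethene stops after one C–Cl bond because the product monochloroalkene is much less reactive.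

Step 4
Reactants: 7 methyl (S)-4-chloro-2-methylpent-4-enoate
Product: 9 (S)-2-chloro-4-methylhex-1-en-5-yne, via (S)-4-chloro-2-methylpent-4-enal 8 (not isolated)
Conditions: i-Bu2AlH (1.05 equiv), CH2Cl2, −78 °C; then MeOH, K2CO3, dimethyl (1-diazo-2-oxopropyl)phosphonate, −78 °C → rt
Reagents that add atoms: dimethyl (1-diazo-2-oxopropyl)phosphonate COP(=O)(OC)C(=[N+]=[N-])C(C)=O
Why: Partial reduction to the aldehyde followed in the same flask by Seyferth–Gilbert homologation with the Ohira–Bestmann reagent, whose mild carbonate conditions avoid epimerisation of the α-stereocentre (C8).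

Step 5
Reactants: 4 [(2S,4R)-2-tert-butyl-5-oxo-4-{[(triisopropylsilyl)oxy]methyl}-1,3-dioxolan-4-yl]acetic acid; 9 (S)-2-chloro-4-methylhex-1-en-5-yne
Product: 11 (2S,5R)-2-tert-butyl-5-[(4S)-6-chloro-4-methylhept-6-en-2-yn-1-yl]-5-{[(triisopropylsilyl)oxy]methyl}-1,3-dioxolan-4-one, via N-(acyloxy)phthalimide ester 10 (not isolated)
Conditions: N-hydroxyphthalimide, DIC, DMAP (cat.), CH2Cl2, rt; then 9 (1.5 equiv), Ir(ppy)3 (1 mol%), CuI (10 mol%), 2,2′:6′,2″-terpyridine (12 mol%), K2CO3, DMF, 450 nm LEDs, rt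
Reagents that add atoms: N-hydroxyphthalimide O=C1N(O)C(=O)c2ccccc12
Why: Photoinduced copper-catalysed decarboxylative alkynylation: excited Ir(ppy)3 reduces the redox-active ester, loss of CO2 gives the primary C5 radical (not a stereocentre), and capture by the copper acetylide followed by reductive elimination forges C5–C6 with C4 and C8 untouched.

Step 6
Reactants: 11 (2S,5R)-2-tert-butyl-5-[(4S)-6-chloro-4-methylhept-6-en-2-yn-1-yl]-5-{[(triisopropylsilyl)oxy]methyl}-1,3-dioxolan-4-one
Product: 12 (2S,5R)-2-tert-butyl-5-[(2Z,4S)-6-chloro-4-methyl-2-(4,4,5,5-tetramethyl-1,3,2-dioxaborolan-2-yl)hepta-2,6-dien-1-yl]-5-{[(triisopropylsilyl)oxy]methyl}-1,3-dioxolan-4-one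
Conditions: HBpin (1.5 equiv), Cy2BH (10 mol%), THF, rt
Reagents that add atoms: pinacolborane CC1(C)OBOC1(C)C
Why: Dialkylborane-catalysed hydroboration with pinacolborane adds B–H syn across the alkyne with boron at C6 (next to the unbranched CH2, away from the α-branched C8), so C5 and C8 end up cis, while the deactivated chloroalkene is left alone.

Step 7
Reactants: 12 (2S,5R)-2-tert-butyl-5-[(2Z,4S)-6-chloro-4-methyl-2-(4,4,5,5-tetramethyl-1,3,2-dioxaborolan-2-yl)hepta-2,6-dien-1-yl]-5-{[(triisopropylsilyl)oxy]methyl}-1,3-dioxolan-4-one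
Product: 13 (2S,5R)-2-tert-butyl-5-[(2E,4S)-6-chloro-2-methoxy-4-methylhepta-2,6-dien-1-yl]-5-{[(triisopropylsilyl)oxy]methyl}-1,3-dioxolan-4-one
Conditions: Cu(OAc)2 (2 equiv), Et3N (3 equiv), MeOH/CH2Cl2 (1:4), 4 Å MS, rt
Reagents that add atoms: methanol CO
Why: Chan–Lam–Evans oxidative C–O coupling, in which transmetalation of the alkenylboronate to divalent copper and C–O reductive elimination proceed with retention, turns the (Z)-boronate into the (E)-methyl enol ether.

Step 8
Reactants: 14 (S)-pent-1-yn-3-ol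
Product: 16 (S,Z)-1-iodo-2-methylpent-1-en-3-ol, via cyclic alkenylmagnesium alkoxide 15 (not isolated)
Conditions: MeMgBr (3 equiv), CuI (10 mol%), Et2O/THF, 0 °C → rt; then I2, −78 → 0 °C
Reagents that add atoms: methylmagnesium bromide C[Mg]Br; iodine II
Why: Duboudin-type copper-catalysed anti-carbomagnesiation of the propargylic magnesium alkoxide puts methyl on C12 and magnesium on C11 in a five-membered chelate, and iodinolysis with retention gives the (Z)-iodide without touching the carbinol centre.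

Step 9
Reactants: 16 (S,Z)-1-iodo-2-methylpent-1-en-3-ol
Product: 17 (S,Z)-1-iodo-2-methylpent-1-en-3-yl propanoate
Conditions: EtCOCl, pyridine, DMAP (cat.), CH2Cl2, 0 °C
Reagents that add atoms: propanoyl chloride CCC(=O)Cl
Why: DMAP-catalysed acylation (esterification) of the secondary allylic alcohol, which touches no stereocentre.

Step 10
Reactants: 17 (S,Z)-1-iodo-2-methylpent-1-en-3-yl propanoate; 13 (2S,5R)-2-tert-butyl-5-[(2E,4S)-6-chloro-2-methoxy-4-methylhepta-2,6-dien-1-yl]-5-{[(triisopropylsilyl)oxy]methyl}-1,3-dioxolan-4-one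
Product: 19 (S,Z)-1-iodo-2-methylpent-1-en-3-yl (2RS,4R,6E,8S)-10-chloro-4-hydroxy-6-methoxy-2,8-dimethyl-3-oxo-4-{[(triisopropylsilyl)oxy]methyl}undeca-6,10-dienoate, via lithium ester enolate 18 (not isolated)
Conditions: 17 (2.5 equiv), LiN(i-Pr)2 (2.6 equiv), THF, −78 °C; then 13, −78 → −50 °C; aq. NH4Cl
Reagents that add atoms: lithium diisopropylamide [Li+].CC(C)[N-]C(C)C
Why: Crossed Claisen condensation in which the non-enolisable dioxolanone (an activated acylal ester) acylates the propionate enolate below the onset of Ireland–Claisen rearrangement, losing pivalaldehyde to unveil the C4 tertiary alcohol without touching C4, while C2 forms as an epimer mixture that is corrected in step 11.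

Step 11
Reactants: 19 (S,Z)-1-iodo-2-methylpent-1-en-3-yl (2RS,4R,6E,8S)-10-chloro-4-hydroxy-6-methoxy-2,8-dimethyl-3-oxo-4-{[(triisopropylsilyl)oxy]methyl}undeca-6,10-dienoate
Product: 20 (3R,5R,7E,9S,12Z,14S)-14-ethyl-5-hydroxy-7-methoxy-3,9,13-trimethyl-11-methylidene-5-{[(triisopropylsilyl)oxy]methyl}-1-oxacyclotetradeca-7,12-diene-2,4-dione
Conditions: NiBr2(bpy) (20 mol%), n-Bu4NBr (0.1 M), DMF, undivided cell, Zn anode, Ni-foam cathode, constant current (2.2 F/mol), 19 added over 10 h to 2 mM, 25 °C; then Et3N (cat.), CH2Cl2, 25 °C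
Reagents that add atoms: none
Why: Proposed new method: Ni-catalysed electroreductive intramolecular alkenyl iodide–alkenyl chloride cross-electrophile coupling as the ring-closing diene synthesis. Cathodically formed zerovalent Ni(bpy) inserts first into the C–I bond of the (Z)-alkenyl iodide with retention; one-electron reduction to an alkenyl complex of monovalent nickel is followed by intramolecular oxidative addition of the slower 2-chloroalkene, and reductive elimination from trivalent nickel forms C10–C11 and the 14-membered ring. The I/Cl reactivity gap enforces cross-selectivity, and slow addition with charge control limits dimers and attack on the allylic ester. The closest known reaction types are the stoichiometric Ni(cod)2-mediated intramolecular coupling of two aryl or alkenyl halides and the Ni-catalysed electroreductive homocoupling of alkenyl halides. The catalytic base then equilibrates C2 to the (2R) epimer under control of the ring stereocentres.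

Step 12
Reactants: 20 (3R,5R,7E,9S,12Z,14S)-14-ethyl-5-hydroxy-7-methoxy-3,9,13-trimethyl-11-methylidene-5-{[(triisopropylsilyl)oxy]methyl}-1-oxacyclotetradeca-7,12-diene-2,4-dione
Product: 21 (3R,5R,7E,9S,12Z,14S)-14-ethyl-5-hydroxy-5-(hydroxymethyl)-7-methoxy-3,9,13-trimethyl-11-methylidene-1-oxacyclotetradeca-7,12-diene-2,4-dione (CNP0325854.3)
Conditions: n-Bu4NF, AcOH (1:1), THF, 0 °C → rt
Reagents that add atoms: none
Why: Fluoride-mediated desilylation buffered to near neutrality frees the primary alcohol without hydrolysing the enol ether, closing it to a cyclic ketal, epimerising C2 or translactonising the β-keto lactone.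

**Compound list**
1 | (S)-malic acid | OC(=O)C[C@H](O)C(=O)O | starting material
2 | [(2S,4S)-2-tert-butyl-5-oxo-1,3-dioxolan-4-yl]acetic acid | CC(C)(C)[C@H]1O[C@@H](CC(=O)O)C(=O)O1 | intermediate
3 | dilithium 2-[(2S)-2-tert-butyl-5-oxido-1,3-dioxol-4-yl]acetate (enolate-carboxylate of 2) | CC(C)(C)[C@H]1OC(CC(=O)[O-])=C([O-])O1.[Li+].[Li+] | intermediate
4 | [(2S,4R)-2-tert-butyl-5-oxo-4-{[(triisopropylsilyl)oxy]methyl}-1,3-dioxolan-4-yl]acetic acid | CC(C)(C)[C@H]1O[C@@](CO[Si](C(C)C)(C(C)C)C(C)C)(CC(=O)O)C(=O)O1 | intermediate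
5 | methyl (R)-3-bromo-2-methylpropanoate | COC(=O)[C@@H](C)CBr | starting material
6 | [(2R)-3-methoxy-2-methyl-3-oxopropyl]zinc bromide | COC(=O)[C@@H](C)C[Zn]Br | intermediate
7 | methyl (S)-4-chloro-2-methylpent-4-enoate | COC(=O)[C@@H](C)CC(Cl)=C | intermediate
8 | (S)-4-chloro-2-methylpent-4-enal | O=C[C@@H](C)CC(Cl)=C | intermediate
9 | (S)-2-chloro-4-methylhex-1-en-5-yne | C#C[C@@H](C)CC(Cl)=C | intermediate
10 | 1,3-dioxoisoindolin-2-yl [(2S,4R)-2-tert-butyl-5-oxo-4-{[(triisopropylsilyl)oxy]methyl}-1,3-dioxolan-4-yl]acetate | CC(C)(C)[C@H]1O[C@@](CO[Si](C(C)C)(C(C)C)C(C)C)(CC(=O)ON2C(=O)c3ccccc3C2=O)C(=O)O1 | intermediate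
11 | (2S,5R)-2-tert-butyl-5-[(4S)-6-chloro-4-methylhept-6-en-2-yn-1-yl]-5-{[(triisopropylsilyl)oxy]methyl}-1,3-dioxolan-4-one | CC(C)(C)[C@H]1O[C@@](CO[Si](C(C)C)(C(C)C)C(C)C)(CC#C[C@@H](C)CC(Cl)=C)C(=O)O1 | intermediate
12 | (2S,5R)-2-tert-butyl-5-[(2Z,4S)-6-chloro-4-methyl-2-(4,4,5,5-tetramethyl-1,3,2-dioxaborolan-2-yl)hepta-2,6-dien-1-yl]-5-{[(triisopropylsilyl)oxy]methyl}-1,3-dioxolan-4-one | CC(C)(C)[C@H]1O[C@@](CO[Si](C(C)C)(C(C)C)C(C)C)(C/C(B2OC(C)(C)C(C)(C)O2)=C\[C@@H](C)CC(Cl)=C)C(=O)O1 | intermediate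
13 | (2S,5R)-2-tert-butyl-5-[(2E,4S)-6-chloro-2-methoxy-4-methylhepta-2,6-dien-1-yl]-5-{[(triisopropylsilyl)oxy]methyl}-1,3-dioxolan-4-one | CC(C)(C)[C@H]1O[C@@](CO[Si](C(C)C)(C(C)C)C(C)C)(C/C(OC)=C\[C@@H](C)CC(Cl)=C)C(=O)O1 | intermediate
14 | (S)-pent-1-yn-3-ol | C#C[C@H](CC)O | starting material
15 | (5S)-5-ethyl-4-methyl-2,5-dihydro-1,2-oxamagnesole (cyclic alkenylmagnesium alkoxide) | CC[C@@H]1O[Mg]C=C1C | intermediate
16 | (S,Z)-1-iodo-2-methylpent-1-en-3-ol | I/C=C(/C)[C@H](CC)O | intermediate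
17 | (S,Z)-1-iodo-2-methylpent-1-en-3-yl propanoate | I/C=C(/C)[C@H](CC)OC(=O)CC | intermediate
18 | lithium 1-{[(1Z,3S)-1-iodo-2-methylpent-1-en-3-yl]oxy}prop-1-en-1-olate (enolate of 17) | I/C=C(/C)[C@H](CC)OC([O-])=CC.[Li+] | intermediate
19 | (S,Z)-1-iodo-2-methylpent-1-en-3-yl (2RS,4R,6E,8S)-10-chloro-4-hydroxy-6-methoxy-2,8-dimethyl-3-oxo-4-{[(triisopropylsilyl)oxy]methyl}undeca-6,10-dienoate | I/C=C(/C)[C@H](CC)OC(=O)C(C)C(=O)[C@](O)(CO[Si](C(C)C)(C(C)C)C(C)C)C/C(OC)=C\[C@@H](C)CC(Cl)=C | intermediate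
20 | (3R,5R,7E,9S,12Z,14S)-14-ethyl-5-hydroxy-7-methoxy-3,9,13-trimethyl-11-methylidene-5-{[(triisopropylsilyl)oxy]methyl}-1-oxacyclotetradeca-7,12-diene-2,4-dione | C=C1/C=C(/C)[C@H](CC)OC(=O)[C@H](C)C(=O)[C@](O)(CO[Si](C(C)C)(C(C)C)C(C)C)C/C(OC)=C\[C@@H](C)C1 | intermediate
21 | (3R,5R,7E,9S,12Z,14S)-14-ethyl-5-hydroxy-5-(hydroxymethyl)-7-methoxy-3,9,13-trimethyl-11-methylidene-1-oxacyclotetradeca-7,12-diene-2,4-dione | C=C1/C=C(/C)[C@H](CC)OC(=O)[C@H](C)C(=O)[C@](O)(CO)C/C(OC)=C\[C@@H](C)C1 | target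

**Totals**
Total step count: 12. Longest linear sequence: 8 steps (from 5 through steps 3, 4, 5, 6, 7, 10, 11, 12; equally long from 1 through steps 1, 2, 5, 6, 7, 10, 11, 12).

**Steps most likely to fail**

Step 11 (the proposed new step). Risks are insertion of zerovalent nickel into the allylic C13–O bond of the β-keto ester, protonation of alkenylnickel intermediates by the acidic C2–H, and oligomerisation. The fallback uses known chemistry, sets out from 13 and 16, and comes back at 20; it closes the ring at the lactone C–O bond instead. Alcohol 16 is treated with i-PrMgCl·LiCl (2.1 equiv) and then ZnCl2 to give the alkenylzinc chloride magnesium alkoxide F7. Negishi coupling of this with the chloroalkene of 13 (Pd2(dba)3, XPhos, THF, 50 °C) forms C10–C11 and gives the diene alcohol F8. Crossed Claisen condensation of F8 with the lithium enolate of S-tert-butyl propanethioate (THF, −78 °C) gives the seco β-keto thioester F9. Silver-mediated macrolactonisation of F9 (AgOCOCF3, Na2HPO4, THF, high dilution), followed by the same base equilibration of C2, gives 20.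

Step 5. The neopentyl-type primary radical may be captured slowly and alkyl-substituted copper acetylides are less efficient than aryl ones. The fallback uses known chemistry, sets out from 4 and 9, and comes back at 11. Acid 4 undergoes Suárez-type decarboxylative iodination (PhI(OAc)2, I2, visible light, CH2Cl2) to the primary iodide F1. This is joined to alkyne 9 by thermal Ni-catalysed alkyl–alkynyl (Sonogashira-type) coupling ([NiCl{N(C6H4-2-NMe2)2}], CuI, Cs2CO3, dioxane, 100 °C) to give 11.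

Step 6. The regioselectivity between C6 (next to a CH2 that carries a quaternary carbon) and C7 (next to the branched C8) may be only moderate. The fallback uses known chemistry, sets out from 11, and comes back at 19; it fixes the regiochemistry with a silicon tether from the C4 oxygen.
- Methanolysis of 11 (K2CO3, MeOH) gives the hydroxy methyl ester F2.
- Silylation with (HMe2Si)2NH gives the dimethylsilyl ether F3.
- Pt-catalysed intramolecular syn-hydrosilylation (Pt2[(CH2=CHSiMe2)2O]3, THF, rt; 5-exo) gives the cyclic alkenylsiloxane F4 with silicon on C6.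
- Iododesilylation with retention (N-iodosuccinimide, MeCN, 0 °C, aqueous work-up) gives the alkenyl iodide F5.
- Cu-catalysed C–O coupling with methanol (CuI, 3,4,7,8-tetramethyl-1,10-phenanthroline, Cs2CO3, MeOH/toluene, 80 °C) gives the enol ether hydroxy ester F6.
- F6, after deprotonation of its hydroxyl with LiN(SiMe3)2, undergoes crossed Claisen condensation with excess enolate 18 to give 19.

Further compounds
F1 | step 5 | (2S,5R)-2-tert-butyl-5-(iodomethyl)-5-{[(triisopropylsilyl)oxy]methyl}-1,3-dioxolan-4-one | CC(C)(C)[C@H]1O[C@@](CO[Si](C(C)C)(C(C)C)C(C)C)(CI)C(=O)O1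
F2 | step 6 | methyl (2R,6S)-8-chloro-2-hydroxy-6-methyl-2-{[(triisopropylsilyl)oxy]methyl}non-8-en-4-ynoate | COC(=O)[C@](O)(CO[Si](C(C)C)(C(C)C)C(C)C)CC#C[C@@H](C)CC(Cl)=C
F3 | step 6 | methyl (2R,6S)-8-chloro-2-[(dimethylsilyl)oxy]-6-methyl-2-{[(triisopropylsilyl)oxy]methyl}non-8-en-4-ynoate | COC(=O)[C@](O[SiH](C)C)(CO[Si](C(C)C)(C(C)C)C(C)C)CC#C[C@@H](C)CC(Cl)=C
F4 | step 6 | methyl (3E,5R)-3-[(2S)-4-chloro-2-methylpent-4-en-1-ylidene]-2,2-dimethyl-5-{[(triisopropylsilyl)oxy]methyl}-1,2-oxasilolane-5-carboxylate | COC(=O)[C@]1(CO[Si](C(C)C)(C(C)C)C(C)C)C/C(=C\[C@@H](C)CC(Cl)=C)[Si](C)(C)O1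
F5 | step 6 | methyl (2R,4E,6S)-8-chloro-2-hydroxy-4-iodo-6-methyl-2-{[(triisopropylsilyl)oxy]methyl}nona-4,8-dienoate | COC(=O)[C@](O)(CO[Si](C(C)C)(C(C)C)C(C)C)C/C(I)=C\[C@@H](C)CC(Cl)=C
F6 | step 6 | methyl (2R,4E,6S)-8-chloro-2-hydroxy-4-methoxy-6-methyl-2-{[(triisopropylsilyl)oxy]methyl}nona-4,8-dienoate | COC(=O)[C@](O)(CO[Si](C(C)C)(C(C)C)C(C)C)C/C(OC)=C\[C@@H](C)CC(Cl)=C
F7 | step 11 | chloro{(1Z,3S)-3-[(chloromagnesio)oxy]-2-methylpent-1-en-1-yl}zinc | Cl[Zn]/C=C(/C)[C@H](CC)O[Mg]Cl
F8 | step 11 | (2S,5R)-2-tert-butyl-5-[(2E,4S,7Z,9S)-9-hydroxy-2-methoxy-4,8-dimethyl-6-methylideneundeca-2,7-dien-1-yl]-5-{[(triisopropylsilyl)oxy]methyl}-1,3-dioxolan-4-one | CC(C)(C)[C@H]1O[C@@](CO[Si](C(C)C)(C(C)C)C(C)C)(C/C(OC)=C\[C@@H](C)CC(=C)/C=C(/C)[C@H](CC)O)C(=O)O1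
F9 | step 11 | S-tert-butyl (2RS,4R,6E,8S,11Z,13S)-4,13-dihydroxy-6-methoxy-2,8,12-trimethyl-10-methylidene-3-oxo-4-{[(triisopropylsilyl)oxy]methyl}pentadeca-6,11-dienethioate | CC(C)(C)SC(=O)C(C)C(=O)[C@](O)(CO[Si](C(C)C)(C(C)C)C(C)C)C/C(OC)=C\[C@@H](C)CC(=C)/C=C(/C)[C@H](CC)O
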